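The data were generated by integration from invented constants; the scatter is artificial.

If Ju can enter the solution at a limited rate, and each Ly lost takes up one dissolved Ju, then the balance of dissolved Ju says that Ly falls by a steady amount per minute, in green as in teal, once that entry is the rate-limiting step. This is our working guess, so we reckon in rates.

| setting | green | teal | flask |
|---|---|---|---|
| Ly | 0.10 M | 0.067 M | 0.10 M |
| Ju | 32 mM (held) | 32 mM (held) | 32 mM (held) |
| remark | the very flask that is asked about, followed so far | run made earlier |  |
| time |  |  | 15 min |

- green (time / s: Wu / %, Ly / %): 20.0: 0, 100.0; 40.0: 0, 99.6; 50.0: 0.3, 99.9; 80.0: 0.3, 99.0; 90.0: 0.2, 99.1; 120: 1.0, 98.2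
- teal (time / min: Wu / %, Ly / %): 0.500: 0, 100.0; 0.833: 0, 99.3; 1.33: 0.3, 99.1; 2.00: 0.9, 98.2; 4.00: 2.6, 94.1; 6.00: 4.7, 88.4

(readings scatter by 0.3 percentage points)

- the analysis behind the earlier runs scatters by 0.3 percentage points, standard deviation
- at the start none of Ju is in solution

- amount of Wu at 15 min, in percent of the Ly charged
- the change that raises the amount of Wu at 15 min, in percent of the Ly charged most ("none" if none brings more than 2 percentage points) (zeta / epsilon / none)
- amount of Wu at 15 min, in percent of the Ly charged, after epsilon

- zeta: doubling the saturation concentration of Ju, all else as stated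
- epsilon: doubling the transfer coefficient of Ju, all else as stated

The rate starts from nothing: no Ju is in solution at the start, and teal still reads 100.0% Ly at 0.500 min. We call the drain the concentration of Ly lost per minute between the last two teal readings, 1.91 mM/min. The window before it gave 1.37 mM/min, so teal was still speeding up and our figure may err low.

Two factors then cut the green flask's Wu in our reckoning. The line through those readings begins at 1.93 min, which leaves a factor 0.871 of the time. Teal's last reading puts 0.405 of the Ly lost into Wu. So we expect the green flask to lose 25.0% of its Ly and hold 10.1% Wu.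

The forecast, for which “Ly loss looks first order in Ly”, differs from us: it says 13% (10.5% to 15.5%), 16.5% after epsilon (13.5% to 20.5%), and zeta.

    Ly + Wy → Ry (k = 2.70 /M/min)
    Ly + Wy → Wu (k = 2.10 /M/min)
    Ju ⇌ Wy, rate k3*(csat - [Wy]) (kL = 0.0840 /min)

The green flask gives 12.5% Wu, 20.5% after epsilon, and zeta gains most, 11 percentage points against 8 points. At 15.0 min in the green flask Wy, the dissolved Ju, is made 1.06 times as fast as it is used up, each step taken net. From 7.50 min to 15.0 min the green flask lost Ly at 2.10 mM/min, beside the drain of 1.91 mM/min. For the same charge left until 40 min, the drain leaves 27.3% of the Ly, and that flask holds 26.7%.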